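**Retrosynthetic overview**
1. The target is a 2,3-trans-2,3-diaryl-2,3-dihydrobenzofuran: ring A is the benzo ring (C3a to C7a), ring B the 2,4-dioxygenated aryl on C2, ring C the 3,5-dioxygenated aryl on C3, ring D the 4-hydroxyphenyl of the C6 side chain.
2. Enabling feature: C3 is the benzylic carbon of ring C, and C3a is the ring-A CH flanked by the two oxygen-bearing carbons C4 and C7a. A temporary 4-OH on ring C makes C3 the methide carbon of a para-quinone methide, and bromines at C5 and C7 leave C3a as the only free ring-A position.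
3. Key disconnection C3–C3a: DDQ oxidation of the ring-C phenol and intramolecular Friedel–Crafts closure of the dihydrofuran ring (the last ring formed), with C3 set trans to the C2 aryl.
4. Earlier disconnections: O1–C2 by Mitsunobu inversion of a CBS-derived (R)-carbinol; the C2–C3 unit by Negishi acylation of a ring-C benzylzinc with a ring-B acid chloride; ring A to ring D by B-alkyl Suzuki coupling.
5. The helpers (ring-C 4-OH as its triflate, two Br, four benzyl ethers) leave in one hydrogenolysis; the ring-B pivalates, which keep C2 configurationally stable, leave last.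

Key step: step 14

Remark: the descriptors of the target correspond to the (2S,3S), 2,3-trans isomer; methyl gallate, 2,4-dihydroxybenzoic acid, 1-(benzyloxy)-4-vinylbenzene and 5-bromoresorcinol are taken as commercial.

**Route**

Step 1
Reactants: 1 methyl gallate (methyl 3,4,5-trihydroxybenzoate)
Product: 2 methyl 3,5-dihydroxy-4-[(4-methoxybenzyl)oxy]benzoate
Conditions: PMBCl (1.0 equiv), KHCO3, KI (cat.), DMF, rt
Reagents that add atoms: 4-methoxybenzyl chloride, COc1ccc(CCl)cc1
Why: Williamson etherification under weak base; the 4-OH (para to the ester, flanked by two hydrogen-bonding hydroxyls) is the most acidic phenol, so hydrogen carbonate should ionise and alkylate it selectively.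

Step 2
Reactants: 2 methyl 3,5-dihydroxy-4-[(4-methoxybenzyl)oxy]benzoate
Product: 3 methyl 3,5-bis(benzyloxy)-4-[(4-methoxybenzyl)oxy]benzoate
Conditions: BnBr (2.3 equiv), K2CO3, DMF, rt
Reagents that add atoms: benzyl bromide, BrCc1ccccc1
Why: exhaustive Williamson benzylation of the two remaining phenols; ester and PMB ether are inert.

Step 3
Reactants: 3 methyl 3,5-bis(benzyloxy)-4-[(4-methoxybenzyl)oxy]benzoate
Product: 4 {3,5-bis(benzyloxy)-4-[(4-methoxybenzyl)oxy]phenyl}methanol
Conditions: LiAlH4, THF, 0 °C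
Reagents that add atoms: none
Why: hydride reduction of the ester to the benzylic alcohol; the three aryl ethers are untouched.

Step 4
Reactants: 4 {3,5-bis(benzyloxy)-4-[(4-methoxybenzyl)oxy]phenyl}methanol
Product: 5 1,3-bis(benzyloxy)-5-(chloromethyl)-2-[(4-methoxybenzyl)oxy]benzene
Conditions: SOCl2, pyridine (1.1 equiv), CH2Cl2, 0 °C
Reagents that add atoms: thionyl chloride, ClS(Cl)=O
Why: chlorodehydroxylation through the chlorosulfite; pyridine buffers HCl so that the acid-labile PMB ether should survive.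

Step 5
Reactants: 6 2,4-dihydroxybenzoic acid
Product: 8 2,4-bis(pivaloyloxy)benzoic acid, via mixed pivalic anhydride 7 (not isolated)
Conditions: PivCl (3.3 equiv), pyridine, DMAP (cat.), CH2Cl2, 0 °C to rt; then H2O, THF, rt
Reagents that add atoms: pivaloyl chloride, CC(C)(C)C(Cl)=O; water, O
Why: DMAP/pyridine O-acylation of both phenols; the carboxyl group is carried as the mixed anhydride 7, which water should cleave at the unhindered aroyl carbonyl while the aryl pivalates remain.

Step 6
Reactants: 8 2,4-bis(pivaloyloxy)benzoic acid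
Product: 9 2,4-bis(pivaloyloxy)benzoyl chloride
Conditions: (COCl)2, DMF (cat.), CH2Cl2, 0 °C to rt
Reagents that add atoms: oxalyl chloride, ClC(=O)C(Cl)=O
Why: acid chloride formation by Vilsmeier-type activation; aryl pivalates are stable under these conditions.

Step 7
Reactants: 5 1,3-bis(benzyloxy)-5-(chloromethyl)-2-[(4-methoxybenzyl)oxy]benzene; 9 2,4-bis(pivaloyloxy)benzoyl chloride
Product: 11 deoxybenzoin ketone [ring B(OPiv)2]–CO–CH2–[ring C(OBn)2(OPMB)], via benzylzinc chloride 10 (not isolated)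
Conditions: 5, Zn dust, LiCl, THF, rt; then 9, Pd(PPh3)4 (3 mol%), THF, 0 °C to rt
Reagents that add atoms: zinc, [Zn] (held only in intermediate 10)
Why: LiCl-assisted zinc insertion into the benzylic chloride followed by Negishi acylation with the acid chloride; organozinc reagents tolerate aryl esters and ethers, and no alkoxide is formed next to the ortho pivalate.

Step 8
Reactants: 11 deoxybenzoin ketone
Product: 12 (R)-carbinol, 4-{(1R)-2-[3,5-bis(benzyloxy)-4-(4-methoxybenzyloxy)phenyl]-1-hydroxyethyl}-1,3-phenylene dipivalate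
Conditions: (S)-2-methyl-CBS-oxazaborolidine (20 mol%), BH3·SMe2, THF, −20 °C; then MeOH
Reagents that add atoms: none
Why: Corey–Bakshi–Shibata reduction; with the aryl group as the large and the benzyl group as the small substituent the (S)-catalyst should give the (R)-carbinol, and esters and ethers are inert to borane at −20 °C.

Step 9
Reactants: 13 1-(benzyloxy)-4-vinylbenzene; 14 5-bromobenzene-1,3-diol (5-bromoresorcinol)
Product: 16 5-{2-[4-(benzyloxy)phenyl]ethyl}benzene-1,3-diol, via B-alkyl-9-BBN borane 15 (not isolated)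
Conditions: 13, 9-BBN, THF, 0 °C to rt; then 14, PdCl2(dppf) (5 mol%), K3PO4 (aq), DMF, 60 °C
Reagents that add atoms: 9-borabicyclo[3.3.1]nonane, B1C2CCCC1CCC2 (held only in intermediate 15)
Why: anti-Markovnikov hydroboration of the styrene and B-alkyl Suzuki–Miyaura coupling with the aryl bromide; the phenols are carried as phenoxides and the benzyl ether is untouched.

Step 10
Reactants: 16 5-{2-[4-(benzyloxy)phenyl]ethyl}benzene-1,3-diol
Product: 17 4,6-dibromo-5-{2-[4-(benzyloxy)phenyl]ethyl}benzene-1,3-diol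
Conditions: NBS (2.05 equiv), CH2Cl2, −20 °C to 0 °C, dark
Reagents that add atoms: N-bromosuccinimide, O=C1CCC(=O)N1Br
Why: electrophilic aromatic bromination; the two positions para to one hydroxyl and ortho to the other react first, as in known 4,6-dihalogenations of 5-alkylresorcinols, which leaves the CH between the hydroxyls free, and ring D is far less activated.

Step 11
Reactants: 17 4,6-dibromo-5-{2-[4-(benzyloxy)phenyl]ethyl}benzene-1,3-diol
Product: 18 5-(benzyloxy)-2,4-dibromo-3-{2-[4-(benzyloxy)phenyl]ethyl}phenol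
Conditions: BnBr (1.0 equiv), K2CO3 (1.0 equiv), acetone, rt; recovered 17 recycled
Reagents that add atoms: benzyl bromide, BrCc1ccccc1
Why: Williamson mono-benzylation of the symmetric diol (statistical), which leaves a single phenol for the Mitsunobu step and ensures that ring C carries the only free phenol at the later triflation.

Step 12
Reactants: 12 (R)-carbinol; 18 5-(benzyloxy)-2,4-dibromo-3-{2-[4-(benzyloxy)phenyl]ethyl}phenol
Product: 19 (S)-aryl ether, ring A–O–CH[ring B(OPiv)2]–CH2–[ring C(OBn)2(OPMB)]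
Conditions: PPh3, DIAD, THF, 0 °C to rt
Reagents that add atoms: none
Why: Mitsunobu etherification; SN2 attack of the acidic ortho-bromophenol on the alkoxyphosphonium ion inverts the carbinol centre and sets (S)-C2, while the pivalates keep ring B electron-poor so that ionisation at this benzylic carbon is suppressed.

Step 13
Reactants: 19 (S)-aryl ether
Product: 20 (S)-aryl ether with free ring-C 4-OH [2,6-bis(benzyloxy)-4-alkylphenol]
Conditions: TFA, 1,3-dimethoxybenzene (10 equiv), CH2Cl2, 0 °C
Reagents that add atoms: none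
Why: acidolysis of the para-methoxybenzyl aryl ether with a cation scavenger; only the PMB group forms a stabilised cation, so benzyl ethers, pivalates and the deactivated benzylic C2–O bond should survive.

Step 14
Reactants: 20 (S)-aryl ether with free ring-C 4-OH
Product: 22 (2S,3S)-2,3-trans-dihydrobenzofuran with ring-C 4-OH free, via para-quinone methide 21 (not isolated)
Conditions: DDQ (1.05 equiv), CH2Cl2, −20 °C; then TFA (10 equiv), −20 °C to 0 °C
Reagents that add atoms: none
Why: DDQ should take the ring-C phenol of 20 (the only free phenol; ring B is deactivated by its pivalates, so the C2–H is not abstracted) through two-electron oxidation to the para-quinone methide 21, whose methide carbon is C3; TFA then protonates the carbonyl oxygen and the resulting 4-hydroxy-3,5-bis(benzyloxy)benzyl cation is attacked by ring A in an intramolecular Friedel–Crafts 1,6-addition. The closest known reaction type is the DDQ/TFA oxidative cyclisation of 4-hydroxy-3,5-dialkoxybenzyl lignans to aryltetralins through para-quinone methides, together with acid-catalysed 1,6-arylations of para-quinone methides. The dihydrofuran ring (O1–C2–C3–C3a–C7a) closes by attack of the aryl carbon C3a on the exocyclic methide carbon, a 5-exo-trig closure with respect to the C3=C(ring C) bond, followed by rearomatisation of rings A and C. The new stereocentre C3 is controlled by the existing C2 centre: in the envelope-like transition state the quinoid ring C turns away from ring B, which should give the 2,3-trans (2S,3S) product, and any minor cis isomer would be removed by chromatography. The step needs regioselectivity on ring A, secured because C5 and C7 carry bromine and C3a is the only free ring-A position, and it needs ring closure to outrun loss of the C2 proton and over-oxidation, which the stabilised cation, the low temperature and the single equivalent of DDQ consumed before acid is added should secure.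

Step 15
Reactants: 22 (2S,3S)-dihydrobenzofuran with ring-C 4-OH free
Product: 23 (2S,3S)-dihydrobenzofuran ring-C 4-triflate
Conditions: Tf2O, pyridine, CH2Cl2, 0 °C
Reagents that add atoms: trifluoromethanesulfonic anhydride, O=S(=O)(OS(=O)(=O)C(F)(F)F)C(F)(F)F
Why: O-sulfonylation of the only free phenol, which turns the auxiliary oxygen into a hydrogenolysable aryl triflate.

Step 16
Reactants: 23 (2S,3S)-dihydrobenzofuran ring-C 4-triflate
Product: 24 (2S,3S)-2-[2,4-bis(pivaloyloxy)phenyl]-3-(3,5-dihydroxyphenyl)-6-[2-(4-hydroxyphenyl)ethyl]-2,3-dihydro-1-benzofuran-4-ol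
Conditions: H2 (1 atm), 10% Pd/C, Et3N, THF/EtOAc, rt
Reagents that add atoms: none
Why: palladium-catalysed hydrogenolysis should remove in one operation the four benzyl ethers, the two aryl bromides and the aryl triflate, with Et3N taking up HBr and TfOH; the pivalates keep ring B electron-poor, which protects the benzylic C2–O1 bond, and no stereocentre is touched.

Step 17
Reactants: 24 ring-B dipivalate of the target
Product: 25 target, (2S,3S)-2-(2,4-dihydroxyphenyl)-3-(3,5-dihydroxyphenyl)-6-[2-(4-hydroxyphenyl)ethyl]-2,3-dihydro-1-benzofuran-4-ol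
Conditions: K2CO3, MeOH (degassed), 0 °C to rt; then Amberlite IR-120 (H+ form)
Reagents that add atoms: none
Why: base-catalysed transesterification (methanolysis) of the two aryl pivalates; C3 cannot epimerise, and any reversible ring opening at C2 through the ring-B quinone methide should reclose to the more stable trans isomer.

**Compound list**
1 | methyl gallate | COC(=O)c1cc(O)c(O)c(O)c1 | starting material
2 | methyl 3,5-dihydroxy-4-[(4-methoxybenzyl)oxy]benzoate | COC(=O)c1cc(O)c(OCc2ccc(OC)cc2)c(O)c1 | intermediate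
3 | methyl 3,5-bis(benzyloxy)-4-[(4-methoxybenzyl)oxy]benzoate | COC(=O)c1cc(OCc2ccccc2)c(OCc2ccc(OC)cc2)c(OCc2ccccc2)c1 | intermediate
4 | {3,5-bis(benzyloxy)-4-[(4-methoxybenzyl)oxy]phenyl}methanol | OCc1cc(OCc2ccccc2)c(OCc2ccc(OC)cc2)c(OCc2ccccc2)c1 | intermediate
5 | 1,3-bis(benzyloxy)-5-(chloromethyl)-2-[(4-methoxybenzyl)oxy]benzene | ClCc1cc(OCc2ccccc2)c(OCc2ccc(OC)cc2)c(OCc2ccccc2)c1 | intermediate
6 | 2,4-dihydroxybenzoic acid | OC(=O)c1ccc(O)cc1O | starting material
7 | 2,4-bis(pivaloyloxy)benzoic pivalic anhydride | CC(C)(C)C(=O)OC(=O)c1ccc(OC(=O)C(C)(C)C)cc1OC(=O)C(C)(C)C | intermediate (not isolated)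
8 | 2,4-bis(pivaloyloxy)benzoic acid | OC(=O)c1ccc(OC(=O)C(C)(C)C)cc1OC(=O)C(C)(C)C | intermediate
9 | 2,4-bis(pivaloyloxy)benzoyl chloride | ClC(=O)c1ccc(OC(=O)C(C)(C)C)cc1OC(=O)C(C)(C)C | intermediate
10 | {3,5-bis(benzyloxy)-4-[(4-methoxybenzyl)oxy]benzyl}zinc chloride | Cl[Zn]Cc1cc(OCc2ccccc2)c(OCc2ccc(OC)cc2)c(OCc2ccccc2)c1 | intermediate (not isolated)
11 | 4-{2-[3,5-bis(benzyloxy)-4-(4-methoxybenzyloxy)phenyl]acetyl}-1,3-phenylene dipivalate | O=C(Cc1cc(OCc2ccccc2)c(OCc2ccc(OC)cc2)c(OCc2ccccc2)c1)c1ccc(OC(=O)C(C)(C)C)cc1OC(=O)C(C)(C)C | intermediate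
12 | 4-{(1R)-2-[3,5-bis(benzyloxy)-4-(4-methoxybenzyloxy)phenyl]-1-hydroxyethyl}-1,3-phenylene dipivalate | O[C@H](Cc1cc(OCc2ccccc2)c(OCc2ccc(OC)cc2)c(OCc2ccccc2)c1)c1ccc(OC(=O)C(C)(C)C)cc1OC(=O)C(C)(C)C | intermediate
13 | 1-(benzyloxy)-4-vinylbenzene | C=Cc1ccc(OCc2ccccc2)cc1 | starting material
14 | 5-bromobenzene-1,3-diol | Oc1cc(O)cc(Br)c1 | starting material
15 | 9-{2-[4-(benzyloxy)phenyl]ethyl}-9-borabicyclo[3.3.1]nonane | c1ccc(cc1)COc1ccc(CCB2C3CCCC2CCC3)cc1 | intermediate (not isolated)
16 | 5-{2-[4-(benzyloxy)phenyl]ethyl}benzene-1,3-diol | Oc1cc(O)cc(CCc2ccc(OCc3ccccc3)cc2)c1 | intermediate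
17 | 4,6-dibromo-5-{2-[4-(benzyloxy)phenyl]ethyl}benzene-1,3-diol | Oc1cc(O)c(Br)c(CCc2ccc(OCc3ccccc3)cc2)c1Br | intermediate
18 | 5-(benzyloxy)-2,4-dibromo-3-{2-[4-(benzyloxy)phenyl]ethyl}phenol | Oc1cc(OCc2ccccc2)c(Br)c(CCc2ccc(OCc3ccccc3)cc2)c1Br | intermediate
19 | 4-{(1S)-1-[5-(benzyloxy)-2,4-dibromo-3-{2-[4-(benzyloxy)phenyl]ethyl}phenoxy]-2-[3,5-bis(benzyloxy)-4-(4-methoxybenzyloxy)phenyl]ethyl}-1,3-phenylene dipivalate | Brc1c(O[C@@H](Cc2cc(OCc3ccccc3)c(OCc3ccc(OC)cc3)c(OCc3ccccc3)c2)c2ccc(OC(=O)C(C)(C)C)cc2OC(=O)C(C)(C)C)cc(OCc2ccccc2)c(Br)c1CCc1ccc(OCc2ccccc2)cc1 | intermediate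
20 | 4-{(1S)-1-[5-(benzyloxy)-2,4-dibromo-3-{2-[4-(benzyloxy)phenyl]ethyl}phenoxy]-2-[3,5-bis(benzyloxy)-4-hydroxyphenyl]ethyl}-1,3-phenylene dipivalate | Brc1c(O[C@@H](Cc2cc(OCc3ccccc3)c(O)c(OCc3ccccc3)c2)c2ccc(OC(=O)C(C)(C)C)cc2OC(=O)C(C)(C)C)cc(OCc2ccccc2)c(Br)c1CCc1ccc(OCc2ccccc2)cc1 | intermediate
21 | para-quinone methide of 20: 4-{(1S)-1-[5-(benzyloxy)-2,4-dibromo-3-{2-[4-(benzyloxy)phenyl]ethyl}phenoxy]-2-[3,5-bis(benzyloxy)-4-oxocyclohexa-2,5-dien-1-ylidene]ethyl}-1,3-phenylene dipivalate | Brc1c(O[C@@H](C=C2C=C(OCc3ccccc3)C(=O)C(OCc3ccccc3)=C2)c2ccc(OC(=O)C(C)(C)C)cc2OC(=O)C(C)(C)C)cc(OCc2ccccc2)c(Br)c1CCc1ccc(OCc2ccccc2)cc1 | intermediate (not isolated)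
22 | (2S,3S)-4-(benzyloxy)-5,7-dibromo-6-{2-[4-(benzyloxy)phenyl]ethyl}-3-[3,5-bis(benzyloxy)-4-hydroxyphenyl]-2-[2,4-bis(pivaloyloxy)phenyl]-2,3-dihydro-1-benzofuran (2,3-trans) | c1ccc(cc1)COc1ccc(CCc2c(Br)c(OCc3ccccc3)c3c(c2Br)O[C@H](c2ccc(OC(=O)C(C)(C)C)cc2OC(=O)C(C)(C)C)[C@H]3c2cc(OCc4ccccc4)c(O)c(OCc4ccccc4)c2)cc1 | intermediate
23 | ring-C 4-trifluoromethanesulfonate of 22 | c1ccc(cc1)COc1ccc(CCc2c(Br)c(OCc3ccccc3)c3c(c2Br)O[C@H](c2ccc(OC(=O)C(C)(C)C)cc2OC(=O)C(C)(C)C)[C@H]3c2cc(OCc4ccccc4)c(OS(=O)(=O)C(F)(F)F)c(OCc4ccccc4)c2)cc1 | intermediate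
24 | (2S,3S)-2-[2,4-bis(pivaloyloxy)phenyl]-3-(3,5-dihydroxyphenyl)-6-[2-(4-hydroxyphenyl)ethyl]-2,3-dihydro-1-benzofuran-4-ol | Oc1ccc(CCc2cc(O)c3c(c2)O[C@H](c2ccc(OC(=O)C(C)(C)C)cc2OC(=O)C(C)(C)C)[C@H]3c2cc(O)cc(O)c2)cc1 | intermediate
25 | (2S,3S)-2-(2,4-dihydroxyphenyl)-3-(3,5-dihydroxyphenyl)-6-[2-(4-hydroxyphenyl)ethyl]-2,3-dihydro-1-benzofuran-4-ol | Oc1ccc(CCc2cc(O)c3c(c2)O[C@H](c2ccc(O)cc2O)[C@H]3c2cc(O)cc(O)c2)cc1 | target

**Step count and risks**
Total steps: 17. Longest linear sequence: 12 steps (steps 1–4, 7, 8, 12–17, from methyl gallate).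

Steps most likely to fail:

1. Step 14. What may go wrong: over-oxidation of the cyclised phenol to the aromatic benzofuran by residual oxidant; loss of the C2 proton from the quinone methide or its cation (enol ether formation and ether cleavage) before the dibrominated ring A attacks; ipso attack at the brominated C7 position. Fallback: oxidation and ring closure are separated. Setting out from 20, Ag2O in CH2Cl2 at rt should give the quinone methide, which is trapped with MeOH to give the benzylic methyl ether of 20 at C3 F1 (mixture of C3 epimers, ether carbon unchanged), isolated free of oxidant. BF3·OEt2 in CH2Cl2 at −78 °C then ionises this para-hydroxybenzyl ether and closes the ring, coming back to the route at 22.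

2. Step 12. What may go wrong: elimination of the activated carbinol to the stilbene, migration of the ortho pivaloyl group to the carbinol oxygen, or participation of the ortho pivalate carbonyl that erodes clean inversion. Fallback: activation and displacement are decoupled. Setting out from 12, MsCl/Et3N in CH2Cl2 at −20 °C gives, with retention, the (R)-methanesulfonate of 12 F2. Its SN2 displacement by the cesium phenoxide of 18 (Cs2CO3, DMF, rt) proceeds with inversion and comes back to the route at 19.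

3. Step 16. What may go wrong: incomplete C–O hydrogenolysis of the hindered ring-C triflate, catalyst poisoning by bromide, or hydrogenolytic opening of the benzylic C2–O1 bond. Fallback: reduction and debenzylation are split and the debenzylation is made non-reductive. Setting out from 23, homogeneous formate reduction (Pd(OAc)2, dppp, HCO2H, Et3N, DMF, 70 °C) removes triflate and bromides to give the tetrabenzyl ether dipivalate F3. BCl3 with pentamethylbenzene in CH2Cl2 at −78 °C then cleaves the four benzyl ethers and comes back to the route at 24.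

Further compounds
F1 | step 14 | benzylic methyl ether of 20 at C3 (C3 epimers) | Brc1c(O[C@@H](C(OC)c2cc(OCc3ccccc3)c(O)c(OCc3ccccc3)c2)c2ccc(OC(=O)C(C)(C)C)cc2OC(=O)C(C)(C)C)cc(OCc2ccccc2)c(Br)c1CCc1ccc(OCc2ccccc2)cc1
F2 | step 12 | (R)-methanesulfonate of 12 | CS(=O)(=O)O[C@H](Cc1cc(OCc2ccccc2)c(OCc2ccc(OC)cc2)c(OCc2ccccc2)c1)c1ccc(OC(=O)C(C)(C)C)cc1OC(=O)C(C)(C)C
F3 | step 16 | (2S,3S)-4-(benzyloxy)-6-{2-[4-(benzyloxy)phenyl]ethyl}-3-[3,5-bis(benzyloxy)phenyl]-2-[2,4-bis(pivaloyloxy)phenyl]-2,3-dihydro-1-benzofuran | c1ccc(cc1)COc1ccc(CCc2cc(OCc3ccccc3)c3c(c2)O[C@H](c2ccc(OC(=O)C(C)(C)C)cc2OC(=O)C(C)(C)C)[C@H]3c2cc(OCc4ccccc4)cc(OCc4ccccc4)c2)cc1
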